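**Retrosynthetic overview**

- The strategy rests on ring atom C5 of the tetrahydrofuran (O1, C2–C5): it is an unsubstituted CH2 between O1 and the benzyl-bearing C4. The ring can therefore be made as a C4=C5 enol ether, and the last step is hydrogenation of that bond together with removal of the three benzyl ethers.
- The C4=C5 bond comes from ring-closing metathesis of an O-vinyl ether on O1 with a 1,1-disubstituted alkene at C4. This closes the only ring built in the route, and the benzylic C2–O1 bond is never ionised.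
- The diene comes from a homoallylic alcohol whose C2/C3 pair is set by an Evans syn aldol of a 3-(arylmethyl)but-3-enoyl imide with 3,4-bis(benzyloxy)benzaldehyde. The imide carbonyl becomes the C3 acetoxymethyl group.
- The acyl chain comes from a Negishi coupling of a benzylzinc chloride with 3-iodobut-3-enoic acid.

Key step: step 9

Remark on the chemistry: ring atoms are numbered O1, C2 (catechol-bearing), C3 (acetoxymethyl), C4 (benzyl), C5 (CH2). The target is read from its SMILES as (2S,3R,4R), that is 2,3-trans and 3,4-cis.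

**Route**

Step 1
Reactants: 1 4-(benzyloxy)-3-methoxybenzyl alcohol
Product: 2 4-(benzyloxy)-3-methoxybenzyl chloride
Conditions: SOCl2, CH2Cl2, 0 °C → 25 °C
Reagents that add atoms: thionyl chloride, O=S(Cl)Cl
Why: Deoxychlorination of an electron-rich benzylic alcohol through its chlorosulfite should be fast and clean, and the aryl benzyl ether is inert to it.

Step 2
Reactants: 3 but-3-ynoic acid
Product: 4 3-iodobut-3-enoic acid
Conditions: 57% aq. HI, 25 °C, dark
Reagents that add atoms: hydrogen iodide, I
Why: Markovnikov hydroiodination of the terminal alkyne (proton to the terminal carbon, iodide to the internal one) should give the 2-iodo-1-alkene with the double bond out of conjugation.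

Step 3
Reactants: 2 4-(benzyloxy)-3-methoxybenzyl chloride; 4 3-iodobut-3-enoic acid
Product: 7 3-[4-(benzyloxy)-3-methoxybenzyl]but-3-enoic acid, via sodium 3-iodobut-3-enoate 5 (not isolated), via benzylzinc chloride 6 (not isolated)
Conditions: 4, NaH (1 equiv.), THF, 0 °C; then 6 (from 2, Zn dust, LiCl, THF, 25 °C), PdCl2(MeCN)2 (5 mol%), DMF, 25 °C; 1 M HCl work-up
Reagents that add atoms: none
Why: Negishi coupling, in which zerovalent palladium formed in the flask inserts into the vinylic C–I bond and takes the benzyl group from zinc; the carboxylate does not quench the zinc reagent and the sp2 coupling should leave the alkene in the β,γ-position.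

Step 4
Reactants: 7 3-[4-(benzyloxy)-3-methoxybenzyl]but-3-enoic acid; 8 (S)-4-benzyloxazolidin-2-one
Product: 11 (S)-4-benzyl-3-{3-[4-(benzyloxy)-3-methoxybenzyl]but-3-enoyl}oxazolidin-2-one, via mixed pivalic anhydride 9 (not isolated), via lithium oxazolidinide 10 (not isolated)
Conditions: 7, PivCl, Et3N, THF, −78 → 0 °C; then 10 (from 8, n-BuLi, THF, −78 °C), −78 → 0 °C
Reagents that add atoms: none
Why: N-acylation of the lithiated Evans auxiliary at the less hindered carbonyl of the mixed anhydride, at a temperature low enough that the β,γ-alkene should not move into conjugation.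

Step 5
Reactants: 11 (S)-4-benzyl-3-{3-[4-(benzyloxy)-3-methoxybenzyl]but-3-enoyl}oxazolidin-2-one; 12 3,4-bis(benzyloxy)benzaldehyde
Product: 15 (S)-4-benzyl-3-[(2S,3S)-3-[3,4-bis(benzyloxy)phenyl]-2-{3-[4-(benzyloxy)-3-methoxyphenyl]prop-1-en-2-yl}-3-hydroxypropanoyl]oxazolidin-2-one, via boron dienolate 13 (not isolated), via boron aldolate 14 (not isolated)
Conditions: n-Bu2BOTf, i-Pr2NEt, CH2Cl2, −78 → 0 °C; 12, −78 → 0 °C; then pH 7 buffer, MeOH, 30% H2O2, 0 °C
Reagents that add atoms: none
Why: Evans syn aldol, in which the Z-boron dienolate reacts at its α-carbon through a chair Zimmerman–Traxler transition state on the face away from the auxiliary benzyl group; this should set the future C2 (S) and C3 as the syn pair that becomes the 2,3-trans ring relation.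

Step 6
Reactants: 15 the syn aldol imide
Product: 16 (1S,2R)-1-[3,4-bis(benzyloxy)phenyl]-2-{3-[4-(benzyloxy)-3-methoxyphenyl]prop-1-en-2-yl}propane-1,3-diol
Conditions: LiBH4, THF, MeOH (1 equiv.), 0 °C
Reagents that add atoms: none
Why: Reductive cleavage of the imide by hydride attack at the exocyclic carbonyl should release the auxiliary and give the primary alcohol without touching the two stereocentres or the alkene.

Step 7
Reactants: 16 the 1,3-diol
Product: 17 (2R,3S)-3-[3,4-bis(benzyloxy)phenyl]-2-{3-[4-(benzyloxy)-3-methoxyphenyl]prop-1-en-2-yl}-3-hydroxypropyl acetate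
Conditions: AcCl, 2,4,6-collidine, CH2Cl2, −78 °C
Reagents that add atoms: acetyl chloride, CC(=O)Cl
Why: Selective O-acylation with an acid chloride and a hindered pyridine base at low temperature should take the primary hydroxyl and leave the hindered secondary benzylic one.

Step 8
Reactants: 17 the primary monoacetate
Product: 18 (2R,3S)-3-[3,4-bis(benzyloxy)phenyl]-2-{3-[4-(benzyloxy)-3-methoxyphenyl]prop-1-en-2-yl}-3-(vinyloxy)propyl acetate
Conditions: butyl vinyl ether (solvent), Pd(OCOCF3)2 (5 mol%), 4,7-diphenyl-1,10-phenanthroline (5 mol%), Et3N (cat.), 75 °C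
Reagents that add atoms: butyl vinyl ether, C=COCCCC
Why: Transfer vinylation catalysed by divalent palladium (oxypalladation of the vinyl donor by the alcohol, then loss of butanol) is driven by the excess donor and exposes neither the benzylic C–O bond to acid nor the acetate to strong base.

Step 9
Reactants: 18 the homoallyl vinyl ether
Product: 19 {(2S,3R)-2-[3,4-bis(benzyloxy)phenyl]-4-[4-(benzyloxy)-3-methoxybenzyl]-2,3-dihydrofuran-3-yl}methyl acetate
Conditions: second-generation Grubbs catalyst RuCl2(=CHPh)(PCy3)(H2IMes) (10 mol%), 1,4-benzoquinone (20 mol%), toluene (0.005 M), 80 °C, Ar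
Reagents that add atoms: none
Why: Ring-closing olefin metathesis, in which the ruthenium benzylidene exchanges onto one terminal alkene of 18, the substrate-bound carbene adds across the other to a ruthenacyclobutane, and cycloreversion releases ethylene and forms C4=C5. The closest known reaction type is ring-closing metathesis of olefinic vinyl ethers to five- and six-membered cyclic enol ethers. The one ring, the 2,3-dihydrofuran O1–C2–C3–C4–C5, is closed by joining C4 to C5 through a metallacyclobutane fused to the forming five-membered ring. No stereocentre is created, C2 and C3 from the aldol are spectators, and the benzylic C2–O1 bond meets no acid. The step needs the two terminal alkenes to react with each other faster than double bonds migrate or chains couple; the absence of any other alkene, high dilution, the bias for five-membered closure and benzoquinone as a scavenger of ruthenium hydrides should secure this.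

Step 10
Reactants: 19 the tribenzyl 2,3-dihydrofuran
Product: 20 {(2S,3R,4R)-2-(3,4-dihydroxyphenyl)-4-(4-hydroxy-3-methoxybenzyl)tetrahydrofuran-3-yl}methyl acetate
Conditions: H2 (1 atm), 10% Pd/C, EtOAc, 25 °C
Reagents that add atoms: none
Why: Heterogeneous hydrogenation with hydrogenolysis, in which H2 should add syn to the C4=C5 enol ether on the ring face opposite the neighbouring C3 acetoxymethyl group, placing the C4 benzyl group cis to it (C4 R), while the three aryl benzyl ethers are cleaved in the same operation.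

**Compound list**

1 | 4-(benzyloxy)-3-methoxybenzyl alcohol | COc1cc(CO)ccc1OCc1ccccc1 | starting material
2 | 4-(benzyloxy)-3-methoxybenzyl chloride | COc1cc(CCl)ccc1OCc1ccccc1 | intermediate
3 | but-3-ynoic acid | C#CCC(=O)O | starting material
4 | 3-iodobut-3-enoic acid | C=C(I)CC(=O)O | intermediate
5 | sodium 3-iodobut-3-enoate | C=C(I)CC(=O)[O-].[Na+] | intermediate
6 | [4-(benzyloxy)-3-methoxybenzyl]zinc chloride | COc1cc(C[Zn]Cl)ccc1OCc1ccccc1 | intermediate
7 | 3-[4-(benzyloxy)-3-methoxybenzyl]but-3-enoic acid | COc1cc(CC(=C)CC(=O)O)ccc1OCc1ccccc1 | intermediate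
8 | (S)-4-benzyloxazolidin-2-one | O=C1OC[C@H](Cc2ccccc2)N1 | starting material
9 | 3-[4-(benzyloxy)-3-methoxybenzyl]but-3-enoic pivalic anhydride | COc1cc(CC(=C)CC(=O)OC(=O)C(C)(C)C)ccc1OCc1ccccc1 | intermediate
10 | lithium (S)-4-benzyl-2-oxooxazolidin-3-ide | O=C1OC[C@H](Cc2ccccc2)[N-]1.[Li+] | intermediate
11 | (S)-4-benzyl-3-{3-[4-(benzyloxy)-3-methoxybenzyl]but-3-enoyl}oxazolidin-2-one | COc1cc(CC(=C)CC(=O)N2C(=O)OC[C@@H]2Cc2ccccc2)ccc1OCc1ccccc1 | intermediate
12 | 3,4-bis(benzyloxy)benzaldehyde | O=Cc1ccc(OCc2ccccc2)c(OCc2ccccc2)c1 | starting material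
13 | (Z)-dibutylboron dienolate of imide 11 | COc1cc(CC(=C)/C=C(\OB(CCCC)CCCC)N2C(=O)OC[C@@H]2Cc2ccccc2)ccc1OCc1ccccc1 | intermediate
14 | dibutylboron aldolate of 15 | COc1cc(CC(=C)[C@H](C(=O)N2C(=O)OC[C@@H]2Cc2ccccc2)[C@H](OB(CCCC)CCCC)c2ccc(OCc3ccccc3)c(OCc3ccccc3)c2)ccc1OCc1ccccc1 | intermediate
15 | (S)-4-benzyl-3-[(2S,3S)-3-[3,4-bis(benzyloxy)phenyl]-2-{3-[4-(benzyloxy)-3-methoxyphenyl]prop-1-en-2-yl}-3-hydroxypropanoyl]oxazolidin-2-one | COc1cc(CC(=C)[C@H](C(=O)N2C(=O)OC[C@@H]2Cc2ccccc2)[C@H](O)c2ccc(OCc3ccccc3)c(OCc3ccccc3)c2)ccc1OCc1ccccc1 | intermediate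
16 | (1S,2R)-1-[3,4-bis(benzyloxy)phenyl]-2-{3-[4-(benzyloxy)-3-methoxyphenyl]prop-1-en-2-yl}propane-1,3-diol | COc1cc(CC(=C)[C@H](CO)[C@H](O)c2ccc(OCc3ccccc3)c(OCc3ccccc3)c2)ccc1OCc1ccccc1 | intermediate
17 | (2R,3S)-3-[3,4-bis(benzyloxy)phenyl]-2-{3-[4-(benzyloxy)-3-methoxyphenyl]prop-1-en-2-yl}-3-hydroxypropyl acetate | COc1cc(CC(=C)[C@H](COC(C)=O)[C@H](O)c2ccc(OCc3ccccc3)c(OCc3ccccc3)c2)ccc1OCc1ccccc1 | intermediate
18 | (2R,3S)-3-[3,4-bis(benzyloxy)phenyl]-2-{3-[4-(benzyloxy)-3-methoxyphenyl]prop-1-en-2-yl}-3-(vinyloxy)propyl acetate | COc1cc(CC(=C)[C@H](COC(C)=O)[C@@H](c2ccc(OCc3ccccc3)c(OCc3ccccc3)c2)OC=C)ccc1OCc1ccccc1 | intermediate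
19 | {(2S,3R)-2-[3,4-bis(benzyloxy)phenyl]-4-[4-(benzyloxy)-3-methoxybenzyl]-2,3-dihydrofuran-3-yl}methyl acetate | COc1cc(CC2=CO[C@H](c3ccc(OCc4ccccc4)c(OCc4ccccc4)c3)[C@H]2COC(C)=O)ccc1OCc1ccccc1 | intermediate
20 | {(2S,3R,4R)-2-(3,4-dihydroxyphenyl)-4-(4-hydroxy-3-methoxybenzyl)tetrahydrofuran-3-yl}methyl acetate | COc1cc(C[C@H]2CO[C@H](c3ccc(O)c(O)c3)[C@H]2COC(C)=O)ccc1O | target

**Step count and risks**

Total steps: 10. Longest linear sequence: 9 steps (steps 1 and 3 to 10; step 2 is a one-step side branch).

Steps most likely to fail: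

1. Step 9 (ring-closing metathesis). The ruthenium carbene may be drained onto the vinyl ether as a slow alkoxy-substituted carbene while the hindered 1,1-disubstituted alkene is engaged too slowly, so that catalyst decay and double-bond migration outrun ring closure.
   Fallback, from 17 to 20, closing the ring by O1–C5 alkylation instead of metathesis: hydroboration of the 1,1-disubstituted alkene of 17 with 9-BBN in THF (one further equivalent is taken up by the free hydroxyl) would give the bis(9-borabicyclononyl) adduct F1. Oxidation with NaBO3·4H2O would give the 1,4-diol F2 as a pair of C4 epimers. TsCl in pyridine at 0 °C should sulfonylate only the primary hydroxyl to the primary tosylate F3. On warming this should close O1–C5 by intramolecular Williamson displacement (5-exo-tet, C2–O1 bond untouched) to the tribenzyl tetrahydrofuran F4. The 3,4-cis epimer would have to be separated by chromatography, since C4 is set here without the ring's help. Hydrogenolysis (H2, Pd/C, EtOAc) then rejoins the route at 20.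

2. Step 10 (hydrogenation and debenzylation). Hydrogen delivery to C4 may be poorly face-selective, because the C2 aryl group sits on the face that must be attacked. The benzylic C2–O1 bond may also undergo hydrogenolysis once the catechol is unmasked.
   Fallback, from 19 to 20, as a staged reduction: the alkene alone would be saturated with H2 over Pd/C poisoned with pyridine in EtOAc, conditions under which aryl benzyl ethers and benzylic C–O bonds should not be cleaved, to give the tribenzyl tetrahydrofuran F5. Its C4 epimers could be separated at this non-polar stage. The benzyl ethers would then be removed by transfer hydrogenolysis (Pd/C, 1,4-cyclohexadiene, EtOH, 25 °C) to reach 20.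

3. Step 8 (O-vinylation). Vinyl transfer to the hindered secondary benzylic hydroxyl is an equilibrium and may stall, with mixed-acetal formation or acetyl migration as competing processes.
   Fallback, from 17 to 18, by acetalisation and elimination: addition of 17 to ethyl vinyl ether (PPTS, CH2Cl2, 0 °C) would give the 1-ethoxyethyl mixed acetal F6. TMSOTf with excess Et3N (CH2Cl2, 0 °C) would then remove ethanol from the less hindered side of the acetal, as its trimethylsilyl ether, to give vinyl ether 18.

**Further compounds**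

F1 | step 9 | O,C-bis(9-borabicyclo[3.3.1]nonan-9-yl) hydroboration adduct of 17 | COc1cc(CC(CB2C3CCCC2CCC3)[C@H](COC(C)=O)[C@H](OB2C3CCCC2CCC3)c2ccc(OCc3ccccc3)c(OCc3ccccc3)c2)ccc1OCc1ccccc1
F2 | step 9 | (2R,3S)-3-[3,4-bis(benzyloxy)phenyl]-2-{1-[4-(benzyloxy)-3-methoxyphenyl]-3-hydroxypropan-2-yl}-3-hydroxypropyl acetate (both C4 epimers) | COc1cc(CC(CO)[C@H](COC(C)=O)[C@H](O)c2ccc(OCc3ccccc3)c(OCc3ccccc3)c2)ccc1OCc1ccccc1
F3 | step 9 | primary p-toluenesulfonate of diol F2 | COc1cc(CC(COS(=O)(=O)c2ccc(C)cc2)[C@H](COC(C)=O)[C@H](O)c2ccc(OCc3ccccc3)c(OCc3ccccc3)c2)ccc1OCc1ccccc1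
F4 | step 9 | {(2S,3R,4R)-2-[3,4-bis(benzyloxy)phenyl]-4-[4-(benzyloxy)-3-methoxybenzyl]tetrahydrofuran-3-yl}methyl acetate | COc1cc(C[C@H]2CO[C@H](c3ccc(OCc4ccccc4)c(OCc4ccccc4)c3)[C@H]2COC(C)=O)ccc1OCc1ccccc1
F5 | step 10 | {(2S,3R,4R)-2-[3,4-bis(benzyloxy)phenyl]-4-[4-(benzyloxy)-3-methoxybenzyl]tetrahydrofuran-3-yl}methyl acetate | COc1cc(C[C@H]2CO[C@H](c3ccc(OCc4ccccc4)c(OCc4ccccc4)c3)[C@H]2COC(C)=O)ccc1OCc1ccccc1
F6 | step 8 | (2R,3S)-3-[3,4-bis(benzyloxy)phenyl]-2-{3-[4-(benzyloxy)-3-methoxyphenyl]prop-1-en-2-yl}-3-(1-ethoxyethoxy)propyl acetate | COc1cc(CC(=C)[C@H](COC(C)=O)[C@@H](c2ccc(OCc3ccccc3)c(OCc3ccccc3)c2)OC(C)OCC)ccc1OCc1ccccc1
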